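**Retrosynthetic overview**

1. After a final desilylation, the side chain is cut between its olefinic CH and the allylic CH2 that lies two carbons from C2 of the pyran ring. This gives E-alkenyl iodide 9 and 2-vinylchromene 18, joined in one flask by hydroboration and B-alkyl Suzuki–Miyaura coupling.
2. Enabling feature: the vinyl group on the hydrogen-free C2 of the pyran ring is the only monosubstituted C=C. Its terminal CH2 takes boron from 9-BBN, while the cis-disubstituted, aryl-conjugated C3=C4 bond of the same ring stays untouched.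
3. 18: the pyran ring comes from Cu-catalysed aryl C–O closure of Z-dienol 17. Its tertiary carbinol comes from Sharpless epoxidation of enynol 13 (Sonogashira product of 11 and 12) and zinc-induced epoxide opening.
4. 9: Zr-catalysed carboalumination and iodination of alkyne 7. The ring stereocentre comes from CBS reduction of enone 1 and Johnson–Claisen transfer of chirality.
5. Ring order: the cyclohexene and benzene rings are bought with 1 and 10; the pyran ring is closed in step 13, before the fragment union.

Key step: step 14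

Remark: 1, 10 and 12 are taken as catalogue compounds; because the chromene stereocentre can be lost only by electrocyclic opening of the pyran ring (strong heating, UV light), everything from step 13 onwards is run at or below 90 °C with light excluded.

**Route**

Step 1
Reactants: 1 2,4,4-trimethylcyclohex-2-en-1-one
Product: 2 (1R)-2,4,4-trimethylcyclohex-2-en-1-ol
Conditions: (S)-2-methyl-CBS-oxazaborolidine (10 mol%), BH3·SMe2 (0.7 equiv), THF, −20 °C; MeOH
Reagents that add atoms: none
Why: Corey–Bakshi–Shibata reduction: the ketone binds to the boron of the oxazaborolidine with its 2-methylalkenyl arm (the larger group) turned away from the catalyst, so the hydride of the coordinated BH3 reaches one carbonyl face only and C1 is set as R, while the α-methyl group keeps the reduction 1,2.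

Step 2
Reactants: 2 (1R)-2,4,4-trimethylcyclohex-2-en-1-ol
Product: 4 ethyl [(1S)-2,6,6-trimethylcyclohex-2-en-1-yl]acetate, via ketene acetal 3 (not isolated)
Conditions: MeC(OEt)3 (6 equiv), EtCO2H (5 mol%), 140 °C, EtOH distilled off
Reagents that add atoms: triethyl orthoacetate CC(OCC)(OCC)OCC
Why: Johnson–Claisen rearrangement: acid-catalysed exchange gives ketene acetal 3, whose suprafacial [3,3] shift forms the new C–C bond at C3 on the ring face from which the C1–O bond departs, so the R carbinol centre is traded for the S ring centre beside the gem-dimethyl carbon and the double bond moves into the C1–C2 position.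

Step 3
Reactants: 4 ethyl [(1S)-2,6,6-trimethylcyclohex-2-en-1-yl]acetate
Product: 5 2-[(1S)-2,6,6-trimethylcyclohex-2-en-1-yl]ethan-1-ol
Conditions: LiAlH4 (1.0 equiv), Et2O, 0 °C; then H2O
Reagents that add atoms: none
Why: Ester reduction with LiAlH4 to the primary alcohol, which leaves the trisubstituted alkene and the non-epimerisable ring stereocentre (it is β to the carbonyl group) unchanged.

Step 4
Reactants: 5 2-[(1S)-2,6,6-trimethylcyclohex-2-en-1-yl]ethan-1-ol
Product: 6 (6S)-6-(2-iodoethyl)-1,5,5-trimethylcyclohex-1-ene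
Conditions: I2 (1.2 equiv), PPh3 (1.2 equiv), imidazole (1.5 equiv), CH2Cl2, 0 → 23 °C
Reagents that add atoms: iodine II
Why: Appel-type iodination: the alkoxyphosphonium ion formed from PPh3 and I2 is displaced by iodide in an SN2 reaction at the primary carbon.

Step 5
Reactants: 6 (6S)-6-(2-iodoethyl)-1,5,5-trimethylcyclohex-1-ene
Product: 7 (6S)-6-(but-3-yn-1-yl)-1,5,5-trimethylcyclohex-1-ene
Conditions: LiC≡CH·H2NCH2CH2NH2 (1.5 equiv), DMSO, 20 °C
Reagents that add atoms: lithium acetylide (used as its ethane-1,2-diamine complex) [Li+].[C-]#C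
Why: SN2 alkylation of the acetylide anion by an unbranched primary iodide in DMSO, the standard two-carbon homologation to a terminal alkyne.

Step 6
Reactants: 7 (6S)-6-(but-3-yn-1-yl)-1,5,5-trimethylcyclohex-1-ene
Product: 9 (6S)-6-[(3E)-4-iodo-3-methylbut-3-en-1-yl]-1,5,5-trimethylcyclohex-1-ene, via alkenylalane 8 (not isolated)
Conditions: Me3Al (2.5 equiv), Cp2ZrCl2 (0.25 equiv), CH2Cl2, 0 → 23 °C; then I2 (1.5 equiv), THF, −30 → 0 °C
Reagents that add atoms: trimethylaluminium C[Al](C)C; iodine II
Why: Zr-catalysed carboalumination (Negishi): methyl and aluminium add syn across the terminal alkyne with aluminium on the terminal carbon to give alkenylalane 8, and iodinolysis of the C–Al bond with retention should give the E iodide, the trisubstituted ring alkene being inert to Me3Al/Cp2ZrCl2.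

Step 7
Reactants: 10 4-bromo-3-iodophenol
Product: 11 (4-bromo-3-iodophenoxy)tri(propan-2-yl)silane
Conditions: TIPSCl (1.1 equiv), imidazole (2 equiv), DMF, 23 °C
Reagents that add atoms: chlorotri(propan-2-yl)silane CC(C)[Si](Cl)(C(C)C)C(C)C
Why: Silyl ether formation: imidazole-activated TIPSCl caps the phenol as a bulky aryl silyl ether that should survive amine bases, titanium alkoxides, zinc, hydrogenation and carbonate and is cleaved by fluoride at the end.

Step 8
Reactants: 11 (4-bromo-3-iodophenoxy)tri(propan-2-yl)silane; 12 (2E)-3-methylpent-2-en-4-yn-1-ol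
Product: 13 (2E)-5-{2-bromo-5-[tri(propan-2-yl)silyloxy]phenyl}-3-methylpent-2-en-4-yn-1-ol
Conditions: PdCl2(PPh3)2 (2 mol%), CuI (4 mol%), Et3N, THF, 23 °C
Reagents that add atoms: none
Why: Sonogashira coupling: zerovalent palladium inserts into the C–I bond much faster than into the neighbouring C–Br bond at room temperature, so the alkynyl–Cu species formed from 12 and CuI is coupled only at the iodine-bearing carbon and the E alkene and free hydroxyl group are carried through.

Step 9
Reactants: 13 (2E)-5-{2-bromo-5-[tri(propan-2-yl)silyloxy]phenyl}-3-methylpent-2-en-4-yn-1-ol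
Product: 14 [(2R,3R)-3-({2-bromo-5-[tri(propan-2-yl)silyloxy]phenyl}ethynyl)-3-methyloxiran-2-yl]methanol
Conditions: Ti(OiPr)4 (0.3 equiv), D-(−)-diethyl tartrate (0.36 equiv), t-BuOOH (2 equiv, in decane), 4 Å molecular sieves, CH2Cl2, −20 °C
Reagents that add atoms: tert-butyl hydroperoxide CC(C)(C)OO
Why: Sharpless asymmetric epoxidation: the allylic alcohol is bound to the Ti(OiPr)4–tartrate complex and D-(−)-tartrate directs the peroxide oxygen to the face that gives the 2R,3R epoxide of an E allylic alcohol (the mirror image of the 2S,3S outcome with L-(+)-tartrate), which fixes the future quaternary centre, while alkyne and arene are inert to t-BuOOH.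

Step 10
Reactants: 14 [(2R,3R)-3-({2-bromo-5-[tri(propan-2-yl)silyloxy]phenyl}ethynyl)-3-methyloxiran-2-yl]methanol
Product: 15 (2S,3R)-3-({2-bromo-5-[tri(propan-2-yl)silyloxy]phenyl}ethynyl)-2-(iodomethyl)-3-methyloxirane
Conditions: I2 (1.2 equiv), PPh3 (1.2 equiv), imidazole (2 equiv), CH2Cl2, 0 °C
Reagents that add atoms: iodine II
Why: Appel-type iodination of the primary alcohol, buffered by imidazole so that the epoxide stays closed; no bond at either stereocentre is broken (the descriptor of the CH carbon changes only because CH2I outranks the ring carbon).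

Step 11
Reactants: 15 (2S,3R)-3-({2-bromo-5-[tri(propan-2-yl)silyloxy]phenyl}ethynyl)-2-(iodomethyl)-3-methyloxirane
Product: 16 (3S)-5-{2-bromo-5-[tri(propan-2-yl)silyloxy]phenyl}-3-methylpent-1-en-4-yn-3-ol
Conditions: Zn dust (3 equiv), EtOH, 60 °C; then H2O
Reagents that add atoms: none
Why: Reductive β-elimination: zinc inserts into the C–I bond and the resulting C–Zn bond expels the neighbouring epoxide oxygen, which creates the vinyl group and releases the tertiary alkoxide without breaking its C–O bond, so the quaternary centre keeps its geometry (its descriptor becomes S only because the ranking of the substituents changes).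

Step 12
Reactants: 16 (3S)-5-{2-bromo-5-[tri(propan-2-yl)silyloxy]phenyl}-3-methylpent-1-en-4-yn-3-ol
Product: 17 (3S,4Z)-5-{2-bromo-5-[tri(propan-2-yl)silyloxy]phenyl}-3-methylpenta-1,4-dien-3-ol
Conditions: H2 (1 atm), Pd/CaCO3 poisoned with Pb(OAc)2 (Lindlar catalyst), quinoline, EtOAc, 23 °C, stopped after 1 equiv of H2
Reagents that add atoms: none
Why: Lindlar semihydrogenation: syn addition of H2 on the lead-poisoned palladium surface should turn the alkyne into the Z alkene that brings the hydroxyl group next to the C–Br bond, with quinoline and metered hydrogen uptake sparing the vinyl group and the aryl bromide.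

Step 13
Reactants: 17 (3S,4Z)-5-{2-bromo-5-[tri(propan-2-yl)silyloxy]phenyl}-3-methylpenta-1,4-dien-3-ol
Product: 18 {[(2S)-2-ethenyl-2-methyl-2H-chromen-6-yl]oxy}tri(propan-2-yl)silane
Conditions: CuI (10 mol%), 3,4,7,8-tetramethyl-1,10-phenanthroline (20 mol%), Cs2CO3 (2 equiv), toluene, 90 °C, dark
Reagents that add atoms: none
Why: Ullmann-type intramolecular C–O coupling: the alkoxide formed with Cs2CO3 binds copper, the aryl C–Br bond held nearby by the Z alkene adds and reductive elimination closes the pyran ring (six-membered, O–aryl bond formed) without touching any bond at the carbinol carbon, which therefore becomes C2 with S configuration, and copper, unlike palladium, offers no Heck pathway to the vinyl group.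

Step 14
Reactants: 18 {[(2S)-2-ethenyl-2-methyl-2H-chromen-6-yl]oxy}tri(propan-2-yl)silane; 9 (6S)-6-[(3E)-4-iodo-3-methylbut-3-en-1-yl]-1,5,5-trimethylcyclohex-1-ene
Product: 20 tri(propan-2-yl){[(2S)-2-methyl-2-{(3E)-4-methyl-6-[(1S)-2,6,6-trimethylcyclohex-2-en-1-yl]hex-3-en-1-yl}-2H-chromen-6-yl]oxy}silane, via alkylborane 19 (not isolated)
Conditions: 9-BBN dimer (0.6 equiv), THF, 0 → 23 °C; then 9 (0.95 equiv), PdCl2(dppf)·CH2Cl2 (5 mol%), AsPh3 (5 mol%), aq. K3PO4 (3 M, 3 equiv), DMF, 23 °C, dark
Reagents that add atoms: none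
Why: 9-BBN adds B–H across the C2 vinyl group by four-centre syn addition with boron on the terminal carbon, borane 19 is activated by phosphate as a borate, and zerovalent palladium formed from PdCl2(dppf) inserts into the C–I bond of 9, takes over the primary alkyl group by transmetalation and releases the sp3–sp2 bond by reductive elimination with retention of the E geometry. The closest known reaction type is the one-pot hydroboration/B-alkyl Suzuki–Miyaura coupling of terminal alkenes with (E)-2-methylalk-1-enyl iodides used to assemble trisubstituted olefins of terpenoids. No ring is closed and no stereocentre is created; C2 of the pyran ring and C1 of the cyclohexene ring carry no reacting bond and should pass through unchanged. The step needs chemoselectivity among the C=C bonds and regioselectivity within the vinyl group: the vinyl group is monosubstituted and sits on a quaternary carbon, whereas the ring C3=C4 bond is cis-disubstituted, conjugated and flanked by that quaternary carbon, so the bulky 9-BBN should react only at the terminal CH2. The trisubstituted ring alkene of 9 is added only after all B–H has been consumed, and the wide bite angle of dppf should make reductive elimination faster than β-hydride elimination of the alkylpalladium intermediate.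

Step 15
Reactants: 20 tri(propan-2-yl){[(2S)-2-methyl-2-{(3E)-4-methyl-6-[(1S)-2,6,6-trimethylcyclohex-2-en-1-yl]hex-3-en-1-yl}-2H-chromen-6-yl]oxy}silane
Product: 21 (2S)-2-methyl-2-{(3E)-4-methyl-6-[(1S)-2,6,6-trimethylcyclohex-2-en-1-yl]hex-3-en-1-yl}-2H-chromen-6-ol
Conditions: Bu4NF (1.2 equiv), AcOH (1.2 equiv), THF, 0 °C
Reagents that add atoms: none
Why: Fluoride-induced desilylation: fluoride attacks silicon and the phenoxide leaves, buffered with AcOH so that it is protonated at once, conditions that should leave the three C=C bonds, the allylic aryl ether and both stereocentres unchanged.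

**Compound list**

1 | 2,4,4-trimethylcyclohex-2-en-1-one | O=C1CCC(C)(C)C=C1C | starting material
2 | (1R)-2,4,4-trimethylcyclohex-2-en-1-ol | O[C@@H]1CCC(C)(C)C=C1C | intermediate
3 | 1-ethoxy-1-{[(1R)-2,4,4-trimethylcyclohex-2-en-1-yl]oxy}ethene (ketene acetal) | C=C(OCC)O[C@@H]1CCC(C)(C)C=C1C | intermediate (not isolated)
4 | ethyl [(1S)-2,6,6-trimethylcyclohex-2-en-1-yl]acetate | CC1=CCCC(C)(C)[C@@H]1CC(=O)OCC | intermediate
5 | 2-[(1S)-2,6,6-trimethylcyclohex-2-en-1-yl]ethan-1-ol | CC1=CCCC(C)(C)[C@@H]1CCO | intermediate
6 | (6S)-6-(2-iodoethyl)-1,5,5-trimethylcyclohex-1-ene | CC1=CCCC(C)(C)[C@@H]1CCI | intermediate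
7 | (6S)-6-(but-3-yn-1-yl)-1,5,5-trimethylcyclohex-1-ene | CC1=CCCC(C)(C)[C@@H]1CCC#C | intermediate
8 | dimethyl{(1E)-2-methyl-4-[(1S)-2,6,6-trimethylcyclohex-2-en-1-yl]but-1-en-1-yl}alane | CC1=CCCC(C)(C)[C@@H]1CC/C(C)=C/[Al](C)C | intermediate (not isolated)
9 | (6S)-6-[(3E)-4-iodo-3-methylbut-3-en-1-yl]-1,5,5-trimethylcyclohex-1-ene | CC1=CCCC(C)(C)[C@@H]1CC/C(C)=C/I | intermediate
10 | 4-bromo-3-iodophenol | Oc1ccc(Br)c(I)c1 | starting material
11 | (4-bromo-3-iodophenoxy)tri(propan-2-yl)silane | CC(C)[Si](Oc1ccc(Br)c(I)c1)(C(C)C)C(C)C | intermediate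
12 | (2E)-3-methylpent-2-en-4-yn-1-ol | OC/C=C(C)/C#C | starting material
13 | (2E)-5-{2-bromo-5-[tri(propan-2-yl)silyloxy]phenyl}-3-methylpent-2-en-4-yn-1-ol | OC/C=C(C)/C#Cc1cc(O[Si](C(C)C)(C(C)C)C(C)C)ccc1Br | intermediate
14 | [(2R,3R)-3-({2-bromo-5-[tri(propan-2-yl)silyloxy]phenyl}ethynyl)-3-methyloxiran-2-yl]methanol | OC[C@H]1O[C@]1(C)C#Cc1cc(O[Si](C(C)C)(C(C)C)C(C)C)ccc1Br | intermediate
15 | (2S,3R)-3-({2-bromo-5-[tri(propan-2-yl)silyloxy]phenyl}ethynyl)-2-(iodomethyl)-3-methyloxirane | IC[C@H]1O[C@]1(C)C#Cc1cc(O[Si](C(C)C)(C(C)C)C(C)C)ccc1Br | intermediate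
16 | (3S)-5-{2-bromo-5-[tri(propan-2-yl)silyloxy]phenyl}-3-methylpent-1-en-4-yn-3-ol | C=C[C@](C)(O)C#Cc1cc(O[Si](C(C)C)(C(C)C)C(C)C)ccc1Br | intermediate
17 | (3S,4Z)-5-{2-bromo-5-[tri(propan-2-yl)silyloxy]phenyl}-3-methylpenta-1,4-dien-3-ol | C=C[C@](C)(O)/C=C\c1cc(O[Si](C(C)C)(C(C)C)C(C)C)ccc1Br | intermediate
18 | {[(2S)-2-ethenyl-2-methyl-2H-chromen-6-yl]oxy}tri(propan-2-yl)silane | C=C[C@@]1(C)C=Cc2cc(O[Si](C(C)C)(C(C)C)C(C)C)ccc2O1 | intermediate
19 | 9-{2-[(2S)-2-methyl-6-{[tri(propan-2-yl)silyl]oxy}-2H-chromen-2-yl]ethyl}-9-borabicyclo[3.3.1]nonane | C(CB1C2CCCC1CCC2)[C@@]1(C)C=Cc2cc(O[Si](C(C)C)(C(C)C)C(C)C)ccc2O1 | intermediate (not isolated)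
20 | tri(propan-2-yl){[(2S)-2-methyl-2-{(3E)-4-methyl-6-[(1S)-2,6,6-trimethylcyclohex-2-en-1-yl]hex-3-en-1-yl}-2H-chromen-6-yl]oxy}silane | CC1=CCCC(C)(C)[C@@H]1CC/C(C)=C/CC[C@@]1(C)C=Cc2cc(O[Si](C(C)C)(C(C)C)C(C)C)ccc2O1 | intermediate
21 | (2S)-2-methyl-2-{(3E)-4-methyl-6-[(1S)-2,6,6-trimethylcyclohex-2-en-1-yl]hex-3-en-1-yl}-2H-chromen-6-ol | CC1=CCCC(C)(C)[C@@H]1CC/C(C)=C/CC[C@@]1(C)C=Cc2cc(O)ccc2O1 | target

**Step count and risks**

Total step count: 15 (six steps to iodide 9, seven to chromene 18, two after their union).
Longest linear sequence: 9 steps (10 → 21, steps 7 to 15).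

Most likely to fail, step 13: C–O bond formation at the crowded tertiary alkoxide may be slow, and the heat then needed may erode the configuration at C2 through reversible electrocyclic opening of the new pyran ring. The fallback changes the order of ring closure and fragment union and sets out from 17. The vinyl group of 17 is hydroborated with 9-BBN (2.3 equiv of B–H, the hydroxyl group being taken up as its borinate) to give the bis-boron adduct F1 (not isolated). F1 is coupled in the same flask with 9 under the conditions of step 14; the alkenyl C–I bond should react at 23 °C while the electron-rich aryl C–Br bond does not, which gives the open-chain bromo alcohol F2. The pyran ring is then closed by Pd-catalysed intramolecular aryl ether formation (Pd(OAc)2, 2-(di-tert-butylphosphino)-1,1'-binaphthyl, Cs2CO3, toluene, 65 °C), where no vinyl group is left for a Heck reaction. This comes back to the route at 20.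

Second, step 2: under acid at 140 °C the allylic C–O bond may ionise (loss of enantiomeric purity, elimination to a diene), or exchange and rearrangement may stall at the crowded terminus beside the gem-dimethyl carbon. The fallback sets out from 2 and uses an Eschenmoser–Claisen rearrangement in a neutral medium. Heating 2 with N,N-dimethylacetamide dimethyl acetal in xylene at 140 °C without acid passes through the ketene N,O-acetal F3 (not isolated) and gives, with the same suprafacial transfer, the amide F4. Reduction of F4 with LiBHEt3 in THF cleaves the C–N bond and comes back to the route at 5.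

Third, step 12: hydrogen uptake may run past the alkyne stage and saturate the vinyl group that the key step needs. The fallback sets out from 14 and reduces the alkyne before any other C=C bond exists. Lindlar hydrogenation of 14 gives the Z-alkenyl epoxy alcohol F5, iodination (I2, PPh3, imidazole, CH2Cl2, 0 °C) gives the epoxy iodide F6, and Zn dust in EtOH opens F6 to the dienol. This comes back to the route at 17.

Further compounds
F1 | step 13 | bis-boron adduct of 17: 9-BBN group on the terminal carbon of the former vinyl group and 9-BBN borinate on the tertiary oxygen, (3S,4Z) | C(CB1C2CCCC1CCC2)[C@](C)(OB1C2CCCC1CCC2)/C=C\c1cc(O[Si](C(C)C)(C(C)C)C(C)C)ccc1Br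
F2 | step 13 | (1Z,3S,6E)-1-{2-bromo-5-[tri(propan-2-yl)silyloxy]phenyl}-3,7-dimethyl-9-[(1S)-2,6,6-trimethylcyclohex-2-en-1-yl]nona-1,6-dien-3-ol | CC1=CCCC(C)(C)[C@@H]1CC/C(C)=C/CC[C@](C)(O)/C=C\c1cc(O[Si](C(C)C)(C(C)C)C(C)C)ccc1Br
F3 | step 2 | N,N-dimethyl-1-{[(1R)-2,4,4-trimethylcyclohex-2-en-1-yl]oxy}ethen-1-amine | C=C(N(C)C)O[C@@H]1CCC(C)(C)C=C1C
F4 | step 2 | N,N-dimethyl-2-[(1S)-2,6,6-trimethylcyclohex-2-en-1-yl]acetamide | CC1=CCCC(C)(C)[C@@H]1CC(=O)N(C)C
F5 | step 12 | [(2R,3R)-3-[(Z)-2-{2-bromo-5-[tri(propan-2-yl)silyloxy]phenyl}ethenyl]-3-methyloxiran-2-yl]methanol | OC[C@H]1O[C@]1(C)/C=C\c1cc(O[Si](C(C)C)(C(C)C)C(C)C)ccc1Br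
F6 | step 12 | (2S,3R)-3-[(Z)-2-{2-bromo-5-[tri(propan-2-yl)silyloxy]phenyl}ethenyl]-2-(iodomethyl)-3-methyloxirane | IC[C@H]1O[C@]1(C)/C=C\c1cc(O[Si](C(C)C)(C(C)C)C(C)C)ccc1Br
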